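All runs come from a simulation with made-up constants, noise included.

How much faster is Xo made at 50% conversion of Ez when Zu is doubled, or raised to 12 µM?

all flasks: Zu 2.5 µM
- ash: Ez 35 mM; run made earlier
- elm: Ez 55 mM; run made earlier
- flask: Ez 25 mM

| run | time / d | Xo / % | Ez / % |
|---|---|---|---|
| ash | 0.333 | 44.3 | 49.6 |
| ash | 1.04 | 100.3 | 0.3 |
| ash | 1.67 | 99.5 | 0 |
| ash | 3.00 | 100.8 | 0.7 |
| ash | 4.00 | 99.6 | 0.5 |
| elm | 0.333 | 28.3 | 68.7 |
| elm | 0.625 | 53.2 | 43.8 |
| elm | 1.04 | 88.9 | 6.9 |
| elm | 2.00 | 100.9 | 0.9 |
| elm | 4.00 | 100.6 | 0.6 |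

(scatter of a reading: 0.5 percentage points)

1. factor on the rate of making Xo when 50% of the Ez are converted (what has only dissolved counts as not reacted) if Zu is charged twice over
2. factor on the rate when 50% of the Ez are converted (what has only dissolved counts as not reacted) if Zu is charged at 12 µM instead

- Ez is a solid; its amount is given per volume of the solution
- at the start none of Ez is in solution
- what has only dissolved of Ez counts as not reacted
- no earlier run changes the charge of Zu; that part of a forecast is a guess

We read a ladder of times from the runs, fastest first.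

1. Averaged up to 1.04 d, the elm run makes Xo at 47.0 mM d⁻¹, and averaged up to 0.333 d, the ash run makes it at 46.6 mM d⁻¹, about the same, so within these readings the rate is zero order in the solid charged.

2. Dividing by the Zu charged gives the turnover frequency, Xo made per Zu per unit time: 18800 d⁻¹, or one cycle in 4.60 s.

3. The ash readings at 0.333 d fall short of the charge by 2.13 mM, which we read as dissolved material. At this rate that pool turns over in 0.0454 d, longer than one cycle.

4. At this rate we reckon that the flask's charge takes 0.532 d to become Xo, longer than the pool's turnover.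

Our reckoning: a constant turnover frequency gives factors of 2 and 4.80, but no run tests this. The forecast gives 1.95 (1.5 to 2.05) and 4.5 (2.8 to 5), holding that “the rate should scale with Zu”, shaded slightly downward.

The simulation gives 1.69 for doubled Zu and 2.50 at 12 µM.

    DzZu → Zu + Xo (k = 1300 h⁻¹)
    Dz + Zu ⇌ DzZu (K = 1800 M⁻¹, k = 2.70 × 10⁶ M⁻¹ h⁻¹)
    Ez ⇌ Dz, rate k3*(cs3 - [Dz]) while solid is left; crystals form when [Dz] > cs3 (solubility = 2.40 mM, k = 2.60 h⁻¹)

The turnover frequency read from the runs is 60.6% of 31000 d⁻¹, the constant of the step from DzZu to Zu + Xo, and in the flask DzZu holds 59.0% of the catalyst at 0.500 d. In the flask with 12 µM of Zu, the factor 2.50 on the rate read from the runs puts the turnover frequency at 9800 d⁻¹, which is 31.6% of that constant, and free Zu is 68.1% of the catalyst at 50% conversion.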